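Assumptions: reagents named without a number are bought. Tetralin atoms are numbered as in the target name (C5 carries the methyl group, C8 the side chain; C2' and C6' are the side-chain stereocentres). The E/Z mixture of 15 is used as such.

## Retrosynthetic overview

1. The benzene ring is bought. The only ring made is the saturated ring, closed last at C4a–C5 by a catalytic asymmetric reductive Friedel–Crafts cyclisation of aryl methyl ketone 23, which sets C5.
2. The cinnamate comes from lipase acylation of the primary alcohol; one hydrogenation removes all benzyl groups and the chain alkene.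
3. The side chain is joined at C3'–C4' by a Wittig reaction of keto-aldehyde 12 with phosphonium salt 19.
4. 12 comes from enal 5 by an iminium-catalysed Mukaiyama–Michael addition (sets C8 and C2' together), two-carbon homologation and thioester reduction; 5 comes from a Heck reaction.
5. 19 comes from achiral enal 15 by iminium-catalysed transfer hydrogenation (sets C6').

## Route

Step 1
Reactants: 1 3-bromo-5-hydroxybenzoic acid
Product: 2 benzyl 3-(benzyloxy)-5-bromobenzoate
Conditions: BnBr (2.3 equiv), K2CO3, DMF, 60 °C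
Reagents that add atoms: benzyl bromide BrCc1ccccc1
Why: Double SN2 O-alkylation (Williamson ether and carboxylate ester formation) masks phenol and acid as benzyl groups that one later hydrogenolysis removes.

Step 2
Reactants: 2 benzyl 3-(benzyloxy)-5-bromobenzoate; 3 3,3-diethoxyprop-1-ene (acrolein diethyl acetal)
Product: 5 benzyl 3-(benzyloxy)-5-[(1E)-3-oxoprop-1-en-1-yl]benzoate, via diethyl acetal 4 (not isolated)
Conditions: Pd(OAc)2 (3 mol%), nBu4NOAc, K2CO3, KCl, DMF, 90 °C; then 2 M HCl, rt
Reagents that add atoms: water O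
Why: Phosphine-free Heck arylation of the acrolein acetal gives the E-cinnamyl acetal, and acidic work-up hydrolyses it to the enal.

Step 3
Reactants: 6 S-ethyl propanethioate
Product: 8 {[(1Z)-1-(ethylsulfanyl)prop-1-en-1-yl]oxy}trimethylsilane, via lithium enolate 7 (not isolated)
Conditions: LiN(iPr)2, THF, −78 °C; then Me3SiCl, −78 °C to rt
Reagents that add atoms: chlorotrimethylsilane C[Si](C)(C)Cl
Why: Kinetic enolisation through a chair-like transition state places methyl cis to sulfur, and O-silylation traps this enolate as the Z silyl ketene thioacetal.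

Step 4
Reactants: 5 benzyl 3-(benzyloxy)-5-[(1E)-3-oxoprop-1-en-1-yl]benzoate; 8 {[(1Z)-1-(ethylsulfanyl)prop-1-en-1-yl]oxy}trimethylsilane
Product: 9 S-ethyl (2R,3S)-3-{3-(benzyloxy)-5-[(benzyloxy)carbonyl]phenyl}-2-methyl-5-oxopentanethioate
Conditions: (2R,5R)-5-benzyl-2-tert-butyl-3-methylimidazolidin-4-one·CCl3CO2H (20 mol%), H2O (2 equiv), CH2Cl2, −55 °C
Reagents that add atoms: none
Why: Iminium-catalysed Mukaiyama–Michael addition: the benzyl and tert-butyl groups of the (2R,5R) catalyst shield the Si face of the E-iminium ion, so the nucleophile adds to the Re face of the β-carbon (3S), and the open transition state of the Z silyl ketene thioacetal gives the 2,3-syn adduct (2R); these are the first stereocentres, made from achiral inputs.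

Step 5
Reactants: 9 S-ethyl (2R,3S)-3-{3-(benzyloxy)-5-[(benzyloxy)carbonyl]phenyl}-2-methyl-5-oxopentanethioate
Product: 11 S-ethyl (2R,3S)-3-{3-(benzyloxy)-5-[(benzyloxy)carbonyl]phenyl}-2-methyl-6-oxoheptanethioate, via enol ether 10 (not isolated)
Conditions: PPh3, 1-chloroethyl ethyl ether, THF, rt; NaN(SiMe3)2, −78 °C; add 9, −78 to 0 °C; then 1 M HCl, THF, rt
Reagents that add atoms: 1-chloroethyl ethyl ether CCOC(C)Cl; water O
Why: Wittig olefination with an α-alkoxy ylide made in the flask attacks the aldehyde much faster than the thioester or benzoate at −78 °C, and mild acid hydrolysis of the enol ether gives the methyl ketone (net two-carbon homologation).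

Step 6
Reactants: 11 S-ethyl (2R,3S)-3-{3-(benzyloxy)-5-[(benzyloxy)carbonyl]phenyl}-2-methyl-6-oxoheptanethioate
Product: 12 benzyl 3-(benzyloxy)-5-[(2R,3S)-2-methyl-1,6-dioxoheptan-3-yl]benzoate
Conditions: Et3SiH (3 equiv), Pd/C (10 wt% Pd, 5 mol%), acetone, rt
Reagents that add atoms: none
Why: Fukuyama reduction converts the thioester into the aldehyde under neutral, aprotic conditions that leave the ketone, the benzyl groups and the α-stereocentre untouched.

Step 7
Reactants: 13 1-(benzyloxy)propan-2-one; 14 (triphenylphosphoranylidene)acetaldehyde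
Product: 15 4-(benzyloxy)-3-methylbut-2-enal (E/Z mixture, E major)
Conditions: toluene, 100 °C
Reagents that add atoms: none
Why: Wittig olefination of the activated α-alkoxy ketone with the stabilised formyl ylide gives the β,β-disubstituted enal; its geometry does not matter for step 8.

Step 8
Reactants: 15 4-(benzyloxy)-3-methylbut-2-enal
Product: 17 (3R)-4-(benzyloxy)-3-methylbutan-1-ol, via aldehyde 16 (not isolated)
Conditions: (S)-2-tert-butyl-3-methylimidazolidin-4-one·CCl3CO2H (20 mol%), Hantzsch ester (1.2 equiv), CHCl3, −30 °C; then NaBH4, EtOH, 0 °C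
Reagents that add atoms: none
Why: Iminium-catalysed transfer hydrogenation: the E and Z iminium ions interconvert, and hydride from the Hantzsch ester adds to the E-iminium face anti to the tert-butyl group to give 3R (about 90% ee expected for this substrate class); NaBH4 then reduces the aldehyde in the same flask.

Step 9
Reactants: 17 (3R)-4-(benzyloxy)-3-methylbutan-1-ol
Product: 19 [(3R)-4-(benzyloxy)-3-methylbutyl]triphenylphosphonium bromide, via bromide 18 (not isolated)
Conditions: CBr4 (1.05 equiv), PPh3 (2.3 equiv), MeCN, 0 °C to rt; then 80 °C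
Reagents that add atoms: tetrabromomethane BrC(Br)(Br)Br; triphenylphosphine c1ccc(cc1)P(c1ccccc1)c1ccccc1
Why: Appel bromination followed by SN2 quaternisation of the primary bromide by the excess PPh3; the stereocentre is not involved.

Step 10
Reactants: 12 benzyl 3-(benzyloxy)-5-[(2R,3S)-2-methyl-1,6-dioxoheptan-3-yl]benzoate; 19 [(3R)-4-(benzyloxy)-3-methylbutyl]triphenylphosphonium bromide
Product: 21 benzyl 3-(benzyloxy)-5-[(5S,6S,7Z,10R)-11-(benzyloxy)-6,10-dimethyl-2-oxoundec-7-en-5-yl]benzoate, via ylide 20 (not isolated)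
Conditions: NaN(SiMe3)2 (1.0 equiv to 19), THF, −78 °C; add 12, −78 to 0 °C
Reagents that add atoms: none
Why: Wittig olefination with the non-stabilised ylide takes the aldehyde in preference to the methyl ketone at low temperature; the Z geometry is irrelevant because the alkene is hydrogenated next.

Step 11
Reactants: 21 benzyl 3-(benzyloxy)-5-[(5S,6S,7Z,10R)-11-(benzyloxy)-6,10-dimethyl-2-oxoundec-7-en-5-yl]benzoate
Product: 22 3-hydroxy-5-[(5S,6S,10R)-11-hydroxy-6,10-dimethyl-2-oxoundecan-5-yl]benzoic acid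
Conditions: H2 (1 atm), Pd(OH)2/C, EtOAc/MeOH, rt
Reagents that add atoms: none
Why: Heterogeneous hydrogenation saturates the alkene and hydrogenolyses the benzyl ester and both benzyl ethers in one operation, while the dialkyl ketone and all stereocentres stay intact.

Step 12
Reactants: 22 3-hydroxy-5-[(5S,6S,10R)-11-hydroxy-6,10-dimethyl-2-oxoundecan-5-yl]benzoic acid
Product: 23 3-hydroxy-5-[(5S,6S,10R)-6,10-dimethyl-2-oxo-11-{[(2E)-3-phenylprop-2-enoyl]oxy}undecan-5-yl]benzoic acid
Conditions: immobilised Candida antarctica lipase B, vinyl cinnamate (3 equiv), tBuOMe/THF, 45 °C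
Reagents that add atoms: vinyl cinnamate C=COC(=O)/C=C/c1ccccc1
Why: Lipase-catalysed irreversible transesterification acylates the primary alcohol only, because phenols and benzoic acids are not substrates of this serine hydrolase and the vinyl leaving group tautomerises to acetaldehyde.

Step 13
Reactants: 23 3-hydroxy-5-[(5S,6S,10R)-6,10-dimethyl-2-oxo-11-{[(2E)-3-phenylprop-2-enoyl]oxy}undecan-5-yl]benzoic acid
Product: 27 (5R,8S)-4-hydroxy-5-methyl-8-[(2S,6R)-6-methyl-7-{[(2E)-3-phenylprop-2-enoyl]oxy}heptan-2-yl]-5,6,7,8-tetrahydronaphthalene-2-carboxylic acid, via carbinol 24 (not isolated), via dihydronaphthalene 25 (not isolated), via o-quinone methide 26 (not isolated)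
Conditions: 3,3'-bis(2,4,6-triisopropylphenyl)-1,1'-binaphthyl-2,2'-diyl N-triflylphosphoramide (10 mol%, used as whichever enantiomer delivers the 5R product), MgSO4, PhCF3, 50 °C; then Hantzsch ester (1.5 equiv), 30 °C
Reagents that add atoms: none
Why: Proposed new method: the strongly acidic chiral phosphoramide protonates the ketone while its basic P=O/sulfonyl oxygen hydrogen-bonds the phenol OH, so an intramolecular Friedel–Crafts hydroxyalkylation closes the six-membered ring at the carbon ortho to OH (the other site is flanked by CO2H); the tertiary o-hydroxybenzylic carbinol 24 loses water to dihydronaphthalene 25, which on reprotonation gives o-quinone methide 26 as a contact ion pair in the chiral pocket, and the Hantzsch ester then delivers hydride to C5 under catalyst control (the remote C8 centre exerts only a weak, possibly opposing 1,4-bias) to set 5R, trans to the C8 side chain; the closest known reaction types are acid-mediated cyclodehydration of 5-aryl-2-pentanones to 1-methyl-3,4-dihydronaphthalenes and chiral phosphoric acid-catalysed transfer hydrogenation of o-quinone methides generated from o-hydroxy-1,1-diarylethylenes.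

## Compound list

1 | 3-bromo-5-hydroxybenzoic acid | OC(=O)c1cc(O)cc(Br)c1 | starting material
2 | benzyl 3-(benzyloxy)-5-bromobenzoate | O=C(OCc1ccccc1)c1cc(OCc2ccccc2)cc(Br)c1 | intermediate
3 | 3,3-diethoxyprop-1-ene | C=CC(OCC)OCC | starting material
4 | benzyl 3-(benzyloxy)-5-[(1E)-3,3-diethoxyprop-1-en-1-yl]benzoate | CCOC(OCC)/C=C/c1cc(OCc2ccccc2)cc(C(=O)OCc2ccccc2)c1 | intermediate
5 | benzyl 3-(benzyloxy)-5-[(1E)-3-oxoprop-1-en-1-yl]benzoate | O=C/C=C/c1cc(OCc2ccccc2)cc(C(=O)OCc2ccccc2)c1 | intermediate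
6 | S-ethyl propanethioate | CCC(=O)SCC | starting material
7 | lithium (1Z)-1-(ethylsulfanyl)prop-1-en-1-olate | C/C=C(\SCC)[O-].[Li+] | intermediate
8 | {[(1Z)-1-(ethylsulfanyl)prop-1-en-1-yl]oxy}trimethylsilane | C/C=C(\SCC)O[Si](C)(C)C | intermediate
9 | S-ethyl (2R,3S)-3-{3-(benzyloxy)-5-[(benzyloxy)carbonyl]phenyl}-2-methyl-5-oxopentanethioate | CCSC(=O)[C@H](C)[C@H](CC=O)c1cc(OCc2ccccc2)cc(C(=O)OCc2ccccc2)c1 | intermediate
10 | S-ethyl (2R,3S)-3-{3-(benzyloxy)-5-[(benzyloxy)carbonyl]phenyl}-6-ethoxy-2-methylhept-5-enethioate (E/Z) | CCSC(=O)[C@H](C)[C@H](CC=C(C)OCC)c1cc(OCc2ccccc2)cc(C(=O)OCc2ccccc2)c1 | intermediate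
11 | S-ethyl (2R,3S)-3-{3-(benzyloxy)-5-[(benzyloxy)carbonyl]phenyl}-2-methyl-6-oxoheptanethioate | CCSC(=O)[C@H](C)[C@H](CCC(C)=O)c1cc(OCc2ccccc2)cc(C(=O)OCc2ccccc2)c1 | intermediate
12 | benzyl 3-(benzyloxy)-5-[(2R,3S)-2-methyl-1,6-dioxoheptan-3-yl]benzoate | O=C[C@H](C)[C@H](CCC(C)=O)c1cc(OCc2ccccc2)cc(C(=O)OCc2ccccc2)c1 | intermediate
13 | 1-(benzyloxy)propan-2-one | CC(=O)COCc1ccccc1 | starting material
14 | (triphenylphosphoranylidene)acetaldehyde | O=CC=P(c1ccccc1)(c1ccccc1)c1ccccc1 | starting material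
15 | 4-(benzyloxy)-3-methylbut-2-enal (E drawn, E/Z mixture used) | O=C/C=C(\C)COCc1ccccc1 | intermediate
16 | (3R)-4-(benzyloxy)-3-methylbutanal | O=CC[C@@H](C)COCc1ccccc1 | intermediate
17 | (3R)-4-(benzyloxy)-3-methylbutan-1-ol | OCC[C@@H](C)COCc1ccccc1 | intermediate
18 | {[(2R)-4-bromo-2-methylbutoxy]methyl}benzene | BrCC[C@@H](C)COCc1ccccc1 | intermediate
19 | [(3R)-4-(benzyloxy)-3-methylbutyl]triphenylphosphonium bromide | [Br-].C[C@H](CC[P+](c1ccccc1)(c1ccccc1)c1ccccc1)COCc1ccccc1 | intermediate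
20 | [(3R)-4-(benzyloxy)-3-methylbutylidene]triphenylphosphorane | C[C@H](CC=P(c1ccccc1)(c1ccccc1)c1ccccc1)COCc1ccccc1 | intermediate
21 | benzyl 3-(benzyloxy)-5-[(5S,6S,7Z,10R)-11-(benzyloxy)-6,10-dimethyl-2-oxoundec-7-en-5-yl]benzoate | C[C@H](C/C=C\[C@H](C)[C@H](CCC(C)=O)c1cc(OCc2ccccc2)cc(C(=O)OCc2ccccc2)c1)COCc1ccccc1 | intermediate
22 | 3-hydroxy-5-[(5S,6S,10R)-11-hydroxy-6,10-dimethyl-2-oxoundecan-5-yl]benzoic acid | C[C@H](CCC[C@H](C)[C@H](CCC(C)=O)c1cc(O)cc(C(=O)O)c1)CO | intermediate
23 | 3-hydroxy-5-[(5S,6S,10R)-6,10-dimethyl-2-oxo-11-{[(2E)-3-phenylprop-2-enoyl]oxy}undecan-5-yl]benzoic acid | C[C@H](CCC[C@H](C)[C@H](CCC(C)=O)c1cc(O)cc(C(=O)O)c1)COC(=O)/C=C/c1ccccc1 | intermediate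
24 | (8S)-4,5-dihydroxy-5-methyl-8-[(2S,6R)-6-methyl-7-{[(2E)-3-phenylprop-2-enoyl]oxy}heptan-2-yl]-5,6,7,8-tetrahydronaphthalene-2-carboxylic acid (C5 epimers) | C[C@H](CCC[C@H](C)[C@@H]1CCC(C)(O)c2c(O)cc(C(=O)O)cc21)COC(=O)/C=C/c1ccccc1 | intermediate
25 | (8S)-4-hydroxy-5-methyl-8-[(2S,6R)-6-methyl-7-{[(2E)-3-phenylprop-2-enoyl]oxy}heptan-2-yl]-7,8-dihydronaphthalene-2-carboxylic acid | C[C@H](CCC[C@H](C)[C@@H]1CC=C(C)c2c(O)cc(C(=O)O)cc21)COC(=O)/C=C/c1ccccc1 | intermediate
26 | (8S)-5-methyl-8-[(2S,6R)-6-methyl-7-{[(2E)-3-phenylprop-2-enoyl]oxy}heptan-2-yl]-4-oxo-4,6,7,8-tetrahydronaphthalene-2-carboxylic acid (o-quinone methide) | C[C@H](CCC[C@H](C)[C@@H]1CCC(C)=C2C(=O)C=C(C(=O)O)C=C21)COC(=O)/C=C/c1ccccc1 | intermediate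
27 | (5R,8S)-4-hydroxy-5-methyl-8-[(2S,6R)-6-methyl-7-{[(2E)-3-phenylprop-2-enoyl]oxy}heptan-2-yl]-5,6,7,8-tetrahydronaphthalene-2-carboxylic acid | C[C@H](CCC[C@H](C)[C@@H]1CC[C@@H](C)c2c(O)cc(C(=O)O)cc21)COC(=O)/C=C/c1ccccc1 | target

## Step count and risks

Total step count: 13. Longest linear sequence: 9 (steps 1, 2, 4, 5, 6, 10, 11, 12, 13, from compound 1).

Most likely to fail, step 13 (the proposed new reductive cyclisation). The para-carboxyl phenol is a weak nucleophile, ring closure could go to the other ortho site of the tether, and the catalyst has to override a probable substrate preference for the cis isomer. The catalyst enantiomer must therefore be confirmed in the first run. The fallback uses known chemistry and sets C5 in the C–C bond-forming event instead of by hydride delivery. It sets out from 23: NaBH4 in MeOH at 0 °C reduces the ketone to the secondary carbinol F1 (epimer mixture). MeSO3H in CH2Cl2 (or TfOH in hexafluoroisopropanol) then effects a classical Friedel–Crafts cyclialkylation. A chair-like closure that keeps both the C8 side chain and the new C5 methyl pseudoaxial, away from the peri positions, should favour the 1,4-trans tetralin; the cis isomer is removed by preparative HPLC. It comes back to the route at 27.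

Second, step 5 (α-alkoxy Wittig next to a thioester). The basic ylide may epimerise C2 of the thioester or be acylated by it. The fallback changes the order of events so that no basic ylide meets the thioester. It sets out from 9: HC(OMe)3, MeOH and catalytic TsOH give the dimethyl acetal F2; Fukuyama reduction gives the acetal aldehyde F3; Wittig reaction with ylide 20 gives the alkene acetal F4; aqueous AcOH/THF releases the aldehyde F5; the same ethoxyethylidene Wittig reaction gives the enol ether F6, whose hydrolysis with 1 M HCl comes back to the route at 21.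

Third, step 12 (lipase acylation). The cinnamoyl donor is a slow substrate for the lipase and conversion may stall. The fallback is chemical over-acylation and selective cleavage. It sets out from 22: cinnamoyl chloride (2.5 equiv) and pyridine, with aqueous work-up that hydrolyses the mixed anhydride, give the bis-cinnamate F7. Pyrrolidine (1.1 equiv) in THF at 0 °C then removes only the aryl ester and comes back to the route at 23.

## Further compounds

F1 | step 13 | 3-hydroxy-5-[(5S,6S,10R)-2-hydroxy-6,10-dimethyl-11-{[(2E)-3-phenylprop-2-enoyl]oxy}undecan-5-yl]benzoic acid (C2 epimers) | C[C@H](CCC[C@H](C)[C@H](CCC(C)O)c1cc(O)cc(C(=O)O)c1)COC(=O)/C=C/c1ccccc1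
F2 | step 5 | S-ethyl (2R,3S)-3-{3-(benzyloxy)-5-[(benzyloxy)carbonyl]phenyl}-5,5-dimethoxy-2-methylpentanethioate | CCSC(=O)[C@H](C)[C@H](CC(OC)OC)c1cc(OCc2ccccc2)cc(C(=O)OCc2ccccc2)c1
F3 | step 5 | benzyl 3-(benzyloxy)-5-[(2R,3S)-5,5-dimethoxy-2-methyl-1-oxopentan-3-yl]benzoate | O=C[C@H](C)[C@H](CC(OC)OC)c1cc(OCc2ccccc2)cc(C(=O)OCc2ccccc2)c1
F4 | step 5 | benzyl 3-(benzyloxy)-5-[(3S,4S,5Z,8R)-9-(benzyloxy)-1,1-dimethoxy-4,8-dimethylnon-5-en-3-yl]benzoate | C[C@H](C/C=C\[C@H](C)[C@H](CC(OC)OC)c1cc(OCc2ccccc2)cc(C(=O)OCc2ccccc2)c1)COCc1ccccc1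
F5 | step 5 | benzyl 3-(benzyloxy)-5-[(3S,4S,5Z,8R)-9-(benzyloxy)-4,8-dimethyl-1-oxonon-5-en-3-yl]benzoate | C[C@H](C/C=C\[C@H](C)[C@H](CC=O)c1cc(OCc2ccccc2)cc(C(=O)OCc2ccccc2)c1)COCc1ccccc1
F6 | step 5 | benzyl 3-(benzyloxy)-5-[(5S,6S,7Z,10R)-11-(benzyloxy)-2-ethoxy-6,10-dimethylundeca-2,7-dien-5-yl]benzoate | C[C@H](C/C=C\[C@H](C)[C@H](CC=C(C)OCC)c1cc(OCc2ccccc2)cc(C(=O)OCc2ccccc2)c1)COCc1ccccc1
F7 | step 12 | 3-[(5S,6S,10R)-6,10-dimethyl-2-oxo-11-{[(2E)-3-phenylprop-2-enoyl]oxy}undecan-5-yl]-5-{[(2E)-3-phenylprop-2-enoyl]oxy}benzoic acid | C[C@H](CCC[C@H](C)[C@H](CCC(C)=O)c1cc(OC(=O)/C=C/c2ccccc2)cc(C(=O)O)c1)COC(=O)/C=C/c1ccccc1
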